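**Strategy.** Everything rests on cutting the C2–C8 bond of the cyclobutane (tricyclo[5.4.0.0^2,8]undecane locants of the target). The key step makes this bond by 4-exo opening of a C8–C9 epoxide by the C2 γ-carbanion of a cycloheptane-1,3-dione dianion. One operation closes the cyclobutane C1–C2–C8–C7 and thereby the seven-membered ring C2–C3–C4–C5–C6–C7–C8, sets the quaternary C2 and leaves the C9 carbinol that becomes the enone. It exploits the 1,3-dioxygenation at C3/C5 next to quaternary C6, which makes C2–H the only γ-acidic site. The precursor is a cis-fused bicyclo[5.4.0]undecane epoxy-dione, assembled from a limonene-derived allylic alcohol by Ireland–Claisen rearrangement.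

Key step: step 8

Remark (locants): skeleton atoms are numbered as in the target, also in earlier intermediates: C1 (CH next to the ketone C11), C2 (cyclobutane C–CH3), C3 and C5 (ester carbinols), C4 (CH2), C6 (CMe2), C7 and C8 (cyclobutane CH), C9 (=C–CH3), C10 (=CH), C11 (C=O).

Remark (assumptions): the starting terpene alcohol is taken as the commercial (1S,4R) isomer, with hydroxyl and isopropenyl on the same ring face. The seven-membered 1,3-diones of steps 6–8 are taken to be mainly diketo tautomers, as cycloheptane-1,3-dione is.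

Step 1
Reactants: 1 (1S,4R)-1-methyl-4-(prop-1-en-2-yl)cyclohex-2-en-1-ol; 2 2-methylpropanoyl chloride
Product: 3 (1S,4R)-1-methyl-4-(prop-1-en-2-yl)cyclohex-2-en-1-yl 2-methylpropanoate
Conditions: n-BuLi, THF, −78 °C; then 2, −78 → 0 °C
Reagents that add atoms: none
Why: Acylation of the preformed lithium alkoxide (alkoxide esterification of a tertiary allylic alcohol) needs no acid and does not ionise the allylic C–O bond, so both stereocentres are kept.

Step 2
Reactants: 3 (1S,4R)-1-methyl-4-(prop-1-en-2-yl)cyclohex-2-en-1-yl 2-methylpropanoate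
Product: 6 2-methyl-2-[(1S,6R)-3-methyl-6-(prop-1-en-2-yl)cyclohex-2-en-1-yl]propanoic acid, via silyl ketene acetal 4 (not isolated), via trimethylsilyl ester 5 (not isolated)
Conditions: LiN(i-Pr)2, THF, −78 °C; Me3SiCl, −78 → 65 °C; then 1 M HCl, rt
Reagents that add atoms: none
Why: Ireland–Claisen rearrangement: the tetrasubstituted silyl ketene acetal (no E/Z issue) shifts suprafacially across the ring face that carries the ester oxygen, so the C6–C7 bond forms cis to the isopropenyl group on C1, which sets C7 and the later cis ring fusion while the quaternary C6 and the C8=C9 alkene are created together.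

Step 3
Reactants: 6 2-methyl-2-[(1S,6R)-3-methyl-6-(prop-1-en-2-yl)cyclohex-2-en-1-yl]propanoic acid
Product: 8 2-[6-(1-hydroxypropan-2-yl)-3-methylcyclohex-2-en-1-yl]-2-methylpropanoic acid (ring centres as in 6; C2 epimers), via bis(9-BBN) adduct 7 (not isolated)
Conditions: 9-BBN (3 equiv), THF, 0 °C → rt; then NaOH, H2O2, 0 °C → rt; then 1 M HCl to pH 3
Reagents that add atoms: hydrogen peroxide, OO
Why: Hydroboration–oxidation with the bulky 9-BBN takes the 1,1-disubstituted isopropenyl alkene in preference to the trisubstituted ring alkene and converts the acid only into its acyloxyborane, which the alkaline work-up cleaves; the new C2 methine forms as an epimer mixture that is of no consequence because C2 is planarised in step 8.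

Step 4
Reactants: 8 2-[6-(1-hydroxypropan-2-yl)-3-methylcyclohex-2-en-1-yl]-2-methylpropanoic acid
Product: 9 3-[6-(1-hydroxypropan-2-yl)-3-methylcyclohex-2-en-1-yl]-3-methylbutan-2-one (ring centres as in 6; C2 epimers)
Conditions: MeLi (4.5 equiv), Et2O–THF, 0 °C → rt; then 1 M HCl, 0 °C
Reagents that add atoms: methyllithium, [Li]C
Why: Addition of methyllithium to the lithium carboxylate (carboxylic acid to methyl ketone conversion) stops at the gem-dialkoxide, which gives the ketone only on work-up, and the quaternary α-carbon C6 disfavours over-addition.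

Step 5
Reactants: 9 3-[6-(1-hydroxypropan-2-yl)-3-methylcyclohex-2-en-1-yl]-3-methylbutan-2-one
Product: 11 2-[4-methyl-2-(2-methyl-3-oxobutan-2-yl)cyclohex-3-en-1-yl]propanenitrile (ring centres as in 6; C2 epimers), via keto aldehyde 10 (not isolated)
Conditions: TEMPO (cat.), PhI(OAc)2 (2.2 equiv), NH4OAc (4 equiv), MeCN–H2O 9:1, rt
Reagents that add atoms: ammonium acetate, [NH4+].CC([O-])=O
Why: One-pot nitroxyl-catalysed ammoxidation (alcohol to aldehyde, condensation with ammonia, oxidation of the aldimine by PhI(OAc)2) gives the nitrile under nearly neutral conditions that leave the hindered ketone and the alkene untouched.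

Step 6
Reactants: 11 2-[4-methyl-2-(2-methyl-3-oxobutan-2-yl)cyclohex-3-en-1-yl]propanenitrile
Product: 13 cis-fused 2,6,6,9-tetramethylbicyclo[5.4.0]undec-8-ene-3,5-dione (C2 epimers), via enaminone 12 (not isolated)
Conditions: KOt-Bu (2.2 equiv), t-BuOH–THF, 60 °C; then 1 M HCl, THF, rt
Reagents that add atoms: water, O
Why: Thorpe–Ziegler-type condensation: the only ketone enolate that can form (at the methyl group C4, C6 being quaternary) adds to the nitrile carbon C3 in a 7-exo-dig closure driven by formation of the conjugated enaminone anion, and acid hydrolysis of this vinylogous amide releases the 1,3-dione; no stereocentre is created and the cis fusion set in step 2 is kept.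

Step 7
Reactants: 13 cis-fused 2,6,6,9-tetramethylbicyclo[5.4.0]undec-8-ene-3,5-dione
Product: 14 8,9-epoxy-2,6,6,9-tetramethylbicyclo[5.4.0]undecane-3,5-dione (oxirane oxygen anti to the C1–C2 and C6–C7 bonds; C2 epimers)
Conditions: dimethyldioxirane (1.1 equiv), acetone, −20 °C
Reagents that add atoms: dimethyldioxirane, CC1(C)OO1
Why: Epoxidation with dimethyldioxirane is neutral and fast for the electron-rich trisubstituted alkene, and the reagent approaches from the convex face, anti to the C6 substituent on the allylic carbon C7 and to the C1–C2 bond, which places the oxirane oxygen where step 8 needs it.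

Step 8
Reactants: 14 8,9-epoxy-2,6,6,9-tetramethylbicyclo[5.4.0]undecane-3,5-dione
Product: 16 9-hydroxy-2,6,6,9-tetramethyltricyclo[5.4.0.0^2,8]undecane-3,5-dione (C1, C2, C7, C8 as in the target; 9-OH anti to C2), via dilithium dienediolate 15 (not isolated)
Conditions: LiN(i-Pr)2 (2.5 equiv), THF–DMPU, −78 → 0 °C → rt; AcOH quench at −78 °C
Reagents that add atoms: none
Why: Proposed new method: LiN(i-Pr)2 forms the C4 diketonate and then removes C2–H, the only α-proton left because C6 is quaternary; the C2 terminus of the resulting dienediolate attacks C8, the secondary epoxide carbon, from the face opposite the oxirane oxygen, and the closest known reaction types are the Stork epoxynitrile cyclisation to cyclobutanes and the γ-alkylation of 1,3-dicarbonyl dianions by epoxides. The cyclobutane C1–C2–C8–C7 closes in the 4-exo-tet mode, and the same C2–C8 bond completes the seven-membered ring C2–C3–C4–C5–C6–C7–C8 as a four-carbon bridge across the 1,3-positions of the cyclobutane. The configuration of the new quaternary C2 is dictated by the existing cis ring fusion (C3 is tied to C6 and therefore ends anti to the C9–C11 bridge, the methyl syn to it), C8 is inverted relative to the epoxide, and C9 keeps the epoxide oxygen as a tertiary carbinol. The step needs C- over O-alkylation, attack by C2 and not by C4, and opening at C8 and not at C9: the terminal carbon of the dianion is its most nucleophilic site, 4-exo attack at secondary C8 is favoured over 5-endo attack at tertiary C9, and the epoxide made in step 7 lies anti to the axial C1–C2 bond.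

Step 9
Reactants: 16 9-hydroxy-2,6,6,9-tetramethyltricyclo[5.4.0.0^2,8]undecane-3,5-dione
Product: 17 (3R,5R)-2,6,6,9-tetramethyltricyclo[5.4.0.0^2,8]undecane-3,5,9-triol
Conditions: (S)-2-methyl-CBS-oxazaborolidine (0.3 equiv), BH3·SMe2 (3 equiv), THF, −20 °C; then MeOH
Reagents that add atoms: none
Why: CBS reduction: both carbonyls are ketones with one quaternary and one methylene flank, the class the oxazaborolidine differentiates reliably, and since the bridging ring has no facial bias of its own the (S)-catalyst is expected to set R at C3 and at C5 (trans-diol), while the tertiary carbinol is inert and no C=C bond is present that borane could hydroborate.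

Step 10
Reactants: 17 (3R,5R)-2,6,6,9-tetramethyltricyclo[5.4.0.0^2,8]undecane-3,5,9-triol; 18 (E)-2-methylbut-2-enoyl chloride (3 equiv)
Product: 19 (3R,5R)-9-hydroxy-2,6,6,9-tetramethyltricyclo[5.4.0.0^2,8]undecane-3,5-diyl bis[(E)-2-methylbut-2-enoate]
Conditions: pyridine, DMAP (cat.), CH2Cl2, 40 °C
Reagents that add atoms: none
Why: DMAP-catalysed acyl transfer esterifies the two neopentyl-type secondary alcohols, the tertiary C9 carbinol is too hindered to react, and the thermodynamically favoured E (tiglate) geometry is retained.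

Step 11
Reactants: 19 (3R,5R)-9-hydroxy-2,6,6,9-tetramethyltricyclo[5.4.0.0^2,8]undecane-3,5-diyl bis[(E)-2-methylbut-2-enoate]
Product: 20 (3R,5R)-2,6,6,9-tetramethyltricyclo[5.4.0.0^2,8]undec-9-ene-3,5-diyl bis[(E)-2-methylbut-2-enoate]
Conditions: Burgess reagent, toluene, 60 °C
Reagents that add atoms: none
Why: Burgess dehydration is a syn elimination of the sulfamate ester without a free carbocation (which would open the cyclobutane), and since C8 is a bridgehead the endocyclic alkene can only form towards C10, giving the trisubstituted C9=C10 bond with the exocyclic methylene isomer as the expected minor by-product.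

Step 12
Reactants: 20 (3R,5R)-2,6,6,9-tetramethyltricyclo[5.4.0.0^2,8]undec-9-ene-3,5-diyl bis[(E)-2-methylbut-2-enoate]
Product: 21 (1R,2R,3R,5R,7S,8R)-2,6,6,9-tetramethyl-11-oxotricyclo[5.4.0.0^2,8]undec-9-ene-3,5-diyl bis[(E)-2-methylbut-2-enoate] (CNP0236543.5)
Conditions: Rh2(C6H10NO)4 (dirhodium tetracaprolactamate, 1 mol %), t-BuOOH (70% aq, 5 equiv), K2CO3, CH2Cl2, rt
Reagents that add atoms: tert-butyl hydroperoxide, CC(C)(C)OO
Why: Dirhodium-caprolactamate-catalysed allylic oxidation with t-BuOOH (the pinene-to-verbenone type of oxidation) converts the only allylic methylene, C11, into the ketone, the other allylic positions being a bridgehead CH and methyl groups and the tiglate alkenes being electron-poor.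

**Compound list**

1 | (1S,4R)-1-methyl-4-(prop-1-en-2-yl)cyclohex-2-en-1-ol | C[C@@]1(O)C=C[C@H](C(C)=C)CC1 | starting material
2 | 2-methylpropanoyl chloride | CC(C)C(Cl)=O | starting material
3 | (1S,4R)-1-methyl-4-(prop-1-en-2-yl)cyclohex-2-en-1-yl 2-methylpropanoate | C[C@@]1(OC(=O)C(C)C)C=C[C@H](C(C)=C)CC1 | intermediate
4 | trimethylsilyl ketene acetal of 3 (not isolated) | C[C@@]1(OC(O[Si](C)(C)C)=C(C)C)C=C[C@H](C(C)=C)CC1 | intermediate
5 | trimethylsilyl ester of 6 (not isolated) | CC1=C[C@H](C(C)(C)C(=O)O[Si](C)(C)C)[C@H](C(C)=C)CC1 | intermediate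
6 | 2-methyl-2-[(1S,6R)-3-methyl-6-(prop-1-en-2-yl)cyclohex-2-en-1-yl]propanoic acid | CC1=C[C@H](C(C)(C)C(=O)O)[C@H](C(C)=C)CC1 | intermediate
7 | bis(9-BBN) adduct of 6: B-alkyl borane at C3 and acyloxyborane (not isolated; C2 epimers) | CC1=C[C@H](C(C)(C)C(=O)OB2C3CCCC2CCC3)[C@H](C(C)CB2C3CCCC2CCC3)CC1 | intermediate
8 | 2-[6-(1-hydroxypropan-2-yl)-3-methylcyclohex-2-en-1-yl]-2-methylpropanoic acid (ring centres as in 6; C2 epimers) | CC1=C[C@H](C(C)(C)C(=O)O)[C@H](C(C)CO)CC1 | intermediate
9 | 3-[6-(1-hydroxypropan-2-yl)-3-methylcyclohex-2-en-1-yl]-3-methylbutan-2-one (ring centres as in 6; C2 epimers) | CC1=C[C@H](C(C)(C)C(C)=O)[C@H](C(C)CO)CC1 | intermediate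
10 | 2-[4-methyl-2-(2-methyl-3-oxobutan-2-yl)cyclohex-3-en-1-yl]propanal (not isolated) | CC1=C[C@H](C(C)(C)C(C)=O)[C@H](C(C)C=O)CC1 | intermediate
11 | 2-[4-methyl-2-(2-methyl-3-oxobutan-2-yl)cyclohex-3-en-1-yl]propanenitrile (ring centres as in 6; C2 epimers) | CC1=C[C@H](C(C)(C)C(C)=O)[C@H](C(C)C#N)CC1 | intermediate
12 | cis-fused 3-amino-2,6,6,9-tetramethylbicyclo[5.4.0]undeca-3,8-dien-5-one (not isolated) | CC1=C[C@H]2[C@@H](CC1)C(C)C(N)=CC(=O)C2(C)C | intermediate
13 | cis-fused 2,6,6,9-tetramethylbicyclo[5.4.0]undec-8-ene-3,5-dione (C2 epimers) | CC1=C[C@H]2[C@@H](CC1)C(C)C(=O)CC(=O)C2(C)C | intermediate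
14 | 8,9-epoxy-2,6,6,9-tetramethylbicyclo[5.4.0]undecane-3,5-dione, oxirane oxygen anti to the C1–C2 and C6–C7 bonds (C2 epimers) | C[C@]12O[C@H]1[C@H]3[C@@H](CC2)C(C)C(=O)CC(=O)C3(C)C | intermediate
15 | dilithium 8,9-epoxy-2,6,6,9-tetramethylbicyclo[5.4.0]undeca-2,4-diene-3,5-diolate (not isolated) | C[C@]12O[C@H]1[C@H]3[C@@H](CC2)C(C)=C([O-])C=C([O-])C3(C)C.[Li+].[Li+] | intermediate
16 | 9-hydroxy-2,6,6,9-tetramethyltricyclo[5.4.0.0^2,8]undecane-3,5-dione (9-OH anti to C2) | O=C1CC(=O)[C@@]2(C)[C@@H]3CC[C@@](C)(O)[C@H]2[C@@H]3C1(C)C | intermediate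
17 | (3R,5R)-2,6,6,9-tetramethyltricyclo[5.4.0.0^2,8]undecane-3,5,9-triol | O[C@@H]1C[C@@H](O)[C@@]2(C)[C@@H]3CC[C@@](C)(O)[C@H]2[C@@H]3C1(C)C | intermediate
18 | (E)-2-methylbut-2-enoyl chloride (tigloyl chloride) | C/C=C(\C)C(Cl)=O | starting material
19 | (3R,5R)-9-hydroxy-2,6,6,9-tetramethyltricyclo[5.4.0.0^2,8]undecane-3,5-diyl bis[(E)-2-methylbut-2-enoate] | C/C=C(\C)C(=O)O[C@@H]1C[C@@H](OC(=O)/C(C)=C/C)[C@@]2(C)[C@@H]3CC[C@@](C)(O)[C@H]2[C@@H]3C1(C)C | intermediate
20 | (3R,5R)-2,6,6,9-tetramethyltricyclo[5.4.0.0^2,8]undec-9-ene-3,5-diyl bis[(E)-2-methylbut-2-enoate] | C/C=C(\C)C(=O)O[C@@H]1C[C@@H](OC(=O)/C(C)=C/C)[C@@]2(C)[C@@H]3CC=C(C)[C@H]2[C@@H]3C1(C)C | intermediate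
21 | (1R,2R,3R,5R,7S,8R)-2,6,6,9-tetramethyl-11-oxotricyclo[5.4.0.0^2,8]undec-9-ene-3,5-diyl bis[(E)-2-methylbut-2-enoate] (CNP0236543.5) | C/C=C(\C)C(=O)O[C@@H]1C[C@@H](OC(=O)/C(C)=C/C)[C@@]2(C)[C@@H]3C(=O)C=C(C)[C@H]2[C@@H]3C1(C)C | target

**Step count and risks**

Total step count: 12. Longest linear sequence: 12 steps (1 → 21).

Steps most likely to fail:

1. Step 8 (Proposed new method). The second deprotonation at the tertiary C2–H may be slow, so that O-alkylation of the diketonate by the epoxide or amide-induced isomerisation of the epoxide outruns the 4-exo C-alkylation. The fallback uses known chemistry, sets out from keto nitrile 11 and comes back to the route at 16. It inverts the order of ring closures, so that the cyclobutane is made by nitrile-anion chemistry and the seven-membered ring C2–C8 is still the last ring to close. The ketone of 11 is masked with ethylene glycol (TsOH cat., benzene, reflux with water removal) as the dioxolane nitrile F1. Dimethyldioxirane then gives the epoxide F2, with oxygen anti to both side chains. KN(SiMe3)2 in toluene (0 °C → rt) effects the Stork epoxynitrile cyclisation, the tertiary nitrile anion opening the epoxide at C8 in the 4-exo mode to the bicyclo[3.1.1]heptane hydroxy nitrile F3; the small linear nitrile is expected to take the position cis to the bulky C6 substituent. PPTS in wet acetone releases the methyl ketone F4. KOt-Bu in t-BuOH–THF closes the seven-membered ring by the enolate–nitrile condensation used in step 6, giving the tricyclic enaminone F5, which aqueous acetic acid should hydrolyse to 16.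

2. Step 9. Partial enolisation of the 1,3-dione towards borane, or incomplete catalyst control in the second hydride transfer, would erode the trans selectivity. The fallback sets out from 16 and comes back at 17. The reduction is stopped after one hydride transfer ((S)-2-methyl-CBS-oxazaborolidine, 0.6 equiv BH3·SMe2, −40 °C), giving the (R)-hydroxy ketones 5-hydroxy-3-one F8 and 3-hydroxy-5-one F9. Both are then reduced with Me4NBH(OAc)3 in MeCN–AcOH at −30 °C (Evans–Saksena hydroxyl-directed anti reduction). Intramolecular hydride delivery from the existing carbinol replaces the second catalyst-controlled step, and both regioisomers converge on the trans-diol 17.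

3. Step 6. The 7-exo-dig addition of the hindered methyl ketone enolate to the branched nitrile may be too slow, so that intermolecular condensation takes over. The fallback sets out from 9 and comes back at 13, bypassing the nitrile. The primary alcohol is oxidised to the keto acid F6 (TEMPO cat., PhI(OAc)2, MeCN–H2O) and esterified with Me3SiCHN2 in MeOH–toluene to the keto methyl ester F7. Intramolecular Claisen condensation (NaH, THF, reflux), in which the methyl ketone enolate is acylated by the ester and the diketonate is the driving force, should give 13.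

Further compounds
F1 | step 8 | 2-{4-methyl-2-[2-(2-methyl-1,3-dioxolan-2-yl)propan-2-yl]cyclohex-3-en-1-yl}propanenitrile (ring centres as in 6) | CC1=C[C@H](C(C)(C)C2(C)OCCO2)[C@H](C(C)C#N)CC1
F2 | step 8 | C8–C9 epoxide of F1 (oxygen anti to both side chains) | C[C@]12O[C@H]1[C@H](C(C)(C)C3(C)OCCO3)[C@H](C(C)C#N)CC2
F3 | step 8 | bicyclo[3.1.1]heptane hydroxy nitrile with C6 dioxolane side chain (C2 nitrile cis to the C6 substituent) | N#C[C@@]1(C)[C@@H]2CC[C@@](C)(O)[C@H]1[C@@H]2C(C)(C)C3(C)OCCO3
F4 | step 8 | bicyclo[3.1.1]heptane hydroxy keto nitrile | N#C[C@@]1(C)[C@@H]2CC[C@@](C)(O)[C@H]1[C@@H]2C(C)(C)C(C)=O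
F5 | step 8 | 3-amino-9-hydroxy-2,6,6,9-tetramethyltricyclo[5.4.0.0^2,8]undec-3-en-5-one | O=C1C=C(N)[C@@]2(C)[C@@H]3CC[C@@](C)(O)[C@H]2[C@@H]3C1(C)C
F6 | step 6 | 2-[4-methyl-2-(2-methyl-3-oxobutan-2-yl)cyclohex-3-en-1-yl]propanoic acid | CC1=C[C@H](C(C)(C)C(C)=O)[C@H](C(C)C(=O)O)CC1
F7 | step 6 | methyl 2-[4-methyl-2-(2-methyl-3-oxobutan-2-yl)cyclohex-3-en-1-yl]propanoate | CC1=C[C@H](C(C)(C)C(C)=O)[C@H](C(C)C(=O)OC)CC1
F8 | step 9 | (5R)-5,9-dihydroxy-2,6,6,9-tetramethyltricyclo[5.4.0.0^2,8]undecan-3-one | O[C@@H]1CC(=O)[C@@]2(C)[C@@H]3CC[C@@](C)(O)[C@H]2[C@@H]3C1(C)C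
F9 | step 9 | (3R)-3,9-dihydroxy-2,6,6,9-tetramethyltricyclo[5.4.0.0^2,8]undecan-5-one | O=C1C[C@@H](O)[C@@]2(C)[C@@H]3CC[C@@](C)(O)[C@H]2[C@@H]3C1(C)C
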